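**Retrosynthetic overview**
1. Glabrol (15) comes from its bis-MOM ether 14 by mild acid, and 14 from the 5,6-dihydro compound 13 by dehydrogenation, so the benzene ring A is formed last.
2. 13 is cut at C2–C3 and O1–C8a into the ring B aldehyde 10 and the bis(silyloxy) triene 7. They are joined by an enantioselective vinylogous Mukaiyama aldol addition, and an acid cyclocondensation then closes ring C.
3. Feature used: O1–C2–C3–C4 of ring C is an aryl aldehyde (O1, C2) bonded to the enol of an acetyl group (C3, C4). Ring A (C4a, C5–C8, C8a), with oxygens on C7 and C8a flanking the prenylated C8, is 2-prenylcyclohexane-1,3-dione at a lower oxidation level.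
4. 7 comes from cyclohexane-1,3-dione by C-prenylation, O-MOM protection, acetylation at C6 of the enone and double O-silylation; 10 comes from 4-hydroxybenzaldehyde by ortho-prenylation and MOM protection.
5. Ring order: ring B is bought, ring A is bought as the dione, ring C is closed in step 8, ring A is aromatised in step 9.

Key step: step 8

Notation: prenyl = 3-methylbut-2-en-1-yl, MOM = methoxymethyl; chroman-4-one numbering (O1, C2, C3, C4, C4a, C5–C8, C8a) is used for the ring-fused compounds.
Assumption: the sense of induction of Ti(OiPr)4 with BINOL known for simple aryl aldehydes is taken to hold, (S)-BINOL sending the nucleophile to the Si face of the aldehyde; if the triene 7 reverses it, (R)-BINOL is used instead.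

**Route**

Step 1
Reactants: 1 cyclohexane-1,3-dione; 2 prenyl bromide (1-bromo-3-methylbut-2-ene)
Product: 3 2-prenylcyclohexane-1,3-dione
Conditions: KOH (1 equiv), H2O, 0 °C → rt
Reagents that add atoms: none
Why: C-alkylation of the potassium enolate of a cyclic 1,3-dione by an allylic bromide in water, where hydrogen bonding to the enolate oxygens disfavours O-alkylation, and the acidic product can be separated from O-alkylated and dialkylated material by extraction into base.

Step 2
Reactants: 3 2-prenylcyclohexane-1,3-dione
Product: 4 3-(methoxymethoxy)-2-prenylcyclohex-2-en-1-one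
Conditions: MOMCl, iPr2NEt, CH2Cl2, 0 °C → rt
Reagents that add atoms: chloromethyl methyl ether (MOMCl), COCCl
Why: O-alkylation of the vinylogous acid by the hard chloromethyl ether, and the symmetry of 3 allows only one enol ether.

Step 3
Reactants: 4 3-(methoxymethoxy)-2-prenylcyclohex-2-en-1-one
Product: 5 6-acetyl-3-(methoxymethoxy)-2-prenylcyclohex-2-en-1-one (largely enolised)
Conditions: LiHMDS (2.2 equiv), THF, −78 °C; then 1-acetylbenzotriazole (1.0 equiv), −78 → 0 °C
Reagents that add atoms: 1-acetyl-1H-benzotriazole, CC(=O)n1nnc2ccccc12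
Why: Kinetic deprotonation of a 3-alkoxy enone takes place at the alpha-prime carbon C6 (Stork–Danheiser enolate, the later C4a) and N-acylbenzotriazoles acylate lithium enolates on carbon (Claisen-type C-acylation), the second equivalent of base taking up the acidic proton of the diketone.

Step 4
Reactants: 5 6-acetyl-3-(methoxymethoxy)-2-prenylcyclohex-2-en-1-one
Product: 6 1-[4-(methoxymethoxy)-3-prenyl-2-(trimethylsilyloxy)cyclohexa-1,3-dien-1-yl]ethan-1-one
Conditions: TMSCl, Et3N, toluene, rt; filtration under argon
Reagents that add atoms: chlorotrimethylsilane (TMSCl), C[Si](C)(C)Cl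
Why: O-silylation of the enolised beta-diketone, expected on the ring oxygen because that enol double bond is conjugated with the C7=C8 enol ether; the isomer silylated on the acetyl oxygen would lead to the same triene in step 5.

Step 5
Reactants: 6 1-[4-(methoxymethoxy)-3-prenyl-2-(trimethylsilyloxy)cyclohexa-1,3-dien-1-yl]ethan-1-one
Product: 7 4-(methoxymethoxy)-3-prenyl-2-(trimethylsilyloxy)-1-[1-(trimethylsilyloxy)ethenyl]cyclohexa-1,3-diene
Conditions: LDA, THF, −78 °C; then TMSCl, −78 → 0 °C; pentane, filtration, used crude
Reagents that add atoms: chlorotrimethylsilane (TMSCl), C[Si](C)(C)Cl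
Why: Kinetic deprotonation of the methyl ketone (its only alpha protons) and O-silylation of the lithium dienolate is the standard second stage in making 1,3-bis(silyloxy)-1,3-dienes from beta-diketones.

Step 6
Reactants: 8 4-hydroxybenzaldehyde; 2 prenyl bromide
Product: 9 4-hydroxy-3-prenylbenzaldehyde
Conditions: KOH, H2O, rt
Reagents that add atoms: none
Why: Ortho C-alkylation of a phenoxide by an allylic bromide in water with the para position blocked by the formyl group, the phenol 9 being separable from the neutral O-prenyl ether.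

Step 7
Reactants: 9 4-hydroxy-3-prenylbenzaldehyde
Product: 10 4-(methoxymethoxy)-3-prenylbenzaldehyde
Conditions: MOMCl, iPr2NEt, CH2Cl2, 0 °C → rt
Reagents that add atoms: chloromethyl methyl ether (MOMCl), COCCl
Why: Williamson-type O-alkylation of the phenol, to which the aldehyde and the prenyl group are inert.

Step 8
Reactants: 7 4-(methoxymethoxy)-3-prenyl-2-(trimethylsilyloxy)-1-[1-(trimethylsilyloxy)ethenyl]cyclohexa-1,3-diene; 10 4-(methoxymethoxy)-3-prenylbenzaldehyde
Product: 13 (2S)-7-(methoxymethoxy)-2-[4-(methoxymethoxy)-3-prenylphenyl]-8-prenyl-2,3,5,6-tetrahydro-4H-chromen-4-one, via silylated aldol adduct 11 (not isolated), via hydroxy diketone 12 (not isolated)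
Conditions: Ti(OiPr)4 (20 mol %), (S)-BINOL (20 mol %), 4 Å MS, THF, −78 → −20 °C; then PPTS (0.3 equiv), water-saturated CH2Cl2, rt → 40 °C
Reagents that add atoms: none
Why: The BINOL complex of tetravalent titanium binds aldehyde 10 and the terminal CH2 of triene 7 adds to the carbonyl carbon in a vinylogous Mukaiyama aldol reaction that makes C2–C3, silyl transfer to the aldolate oxygen releasing the catalyst and leaving 11. The closest known reactions are the titanium–BINOL-catalysed aldol additions of 1,3-bis(trimethylsilyloxy)-1,3-dienes from beta-keto esters and beta-diketones to aryl aldehydes, whose adducts cyclise to 2-aryl-2,3-dihydropyran-4-ones on acid treatment. PPTS in wet solvent removes both silyl groups to give 12, whose C2 hydroxyl attacks C8a (6-exo-trig on the C8a carbonyl of the diketo form, equally a 6-endo-trig addition–elimination on the enol), and loss of water gives the vinylogous ester and closes ring C through O1–C8a, the silicon leaving as hexamethyldisiloxane. C2 is the only new stereocentre and is set by the catalyst, (S)-BINOL being chosen so that the Si face of the aldehyde is attacked, which gives 2S, and the C2–O bond is not broken afterwards. The step needs attack by the triene terminus and not by C4a or C8, and the terminal CH2 is the only unsubstituted nucleophilic carbon while the other two are fully substituted. A weak acid is used for the closure so that the MOM groups and the benzylic C2–O bond, which a strong acid could ionise, are kept.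

Step 9
Reactants: 13 (2S)-7-(methoxymethoxy)-2-[4-(methoxymethoxy)-3-prenylphenyl]-8-prenyl-2,3,5,6-tetrahydro-4H-chromen-4-one
Product: 14 (2S)-7-(methoxymethoxy)-2-[4-(methoxymethoxy)-3-prenylphenyl]-8-prenylchroman-4-one
Conditions: DDQ (1.05 equiv), toluene, 0 °C → rt
Reagents that add atoms: none
Why: Quinone dehydrogenation (hydride abstraction at C5 to a cation stabilised by O1 and the C7 oxygen, then loss of the C6 proton) is driven by formation of the benzene ring and should be much faster than attack of DDQ at C2–H or at the prenyl CH2 groups when one equivalent is used cold, so C2 keeps its configuration.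

Step 10
Reactants: 14 (2S)-7-(methoxymethoxy)-2-[4-(methoxymethoxy)-3-prenylphenyl]-8-prenylchroman-4-one
Product: 15 glabrol, (2S)-7-hydroxy-2-(4-hydroxy-3-prenylphenyl)-8-prenylchroman-4-one
Conditions: HCl (3 M aq), MeOH, 50 °C, short reaction time
Reagents that add atoms: none
Why: Acid-catalysed acetal exchange of the two aryl MOM ethers with methanol, the usual way to free ortho-prenyl phenols of flavanones, run briefly so that the phenols do not add to the prenyl double bonds and the flavanone ring is not opened.

**Compound list**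
1 | cyclohexane-1,3-dione | O=C1CCCC(=O)C1 | starting material
2 | prenyl bromide (1-bromo-3-methylbut-2-ene) | CC(C)=CCBr | starting material
3 | 2-(3-methylbut-2-en-1-yl)cyclohexane-1,3-dione | CC(C)=CCC1C(=O)CCCC1=O | intermediate
4 | 3-(methoxymethoxy)-2-(3-methylbut-2-en-1-yl)cyclohex-2-en-1-one | COCOC1=C(CC=C(C)C)C(=O)CCC1 | intermediate
5 | 6-acetyl-3-(methoxymethoxy)-2-(3-methylbut-2-en-1-yl)cyclohex-2-en-1-one | COCOC1=C(CC=C(C)C)C(=O)C(C(C)=O)CC1 | intermediate
6 | 1-[4-(methoxymethoxy)-3-(3-methylbut-2-en-1-yl)-2-(trimethylsilyloxy)cyclohexa-1,3-dien-1-yl]ethan-1-one | CC(=O)C1=C(O[Si](C)(C)C)C(CC=C(C)C)=C(OCOC)CC1 | intermediate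
7 | 4-(methoxymethoxy)-3-(3-methylbut-2-en-1-yl)-2-(trimethylsilyloxy)-1-[1-(trimethylsilyloxy)ethenyl]cyclohexa-1,3-diene | C=C(O[Si](C)(C)C)C1=C(O[Si](C)(C)C)C(CC=C(C)C)=C(OCOC)CC1 | intermediate
8 | 4-hydroxybenzaldehyde | O=Cc1ccc(O)cc1 | starting material
9 | 4-hydroxy-3-(3-methylbut-2-en-1-yl)benzaldehyde | CC(C)=CCc1cc(C=O)ccc1O | intermediate
10 | 4-(methoxymethoxy)-3-(3-methylbut-2-en-1-yl)benzaldehyde | CC(C)=CCc1cc(C=O)ccc1OCOC | intermediate
11 | (3S)-1-[4-(methoxymethoxy)-3-(3-methylbut-2-en-1-yl)-2-(trimethylsilyloxy)cyclohexa-1,3-dien-1-yl]-3-[4-(methoxymethoxy)-3-(3-methylbut-2-en-1-yl)phenyl]-3-(trimethylsilyloxy)propan-1-one | CC(C)=CCc1cc([C@@H](O[Si](C)(C)C)CC(=O)C2=C(O[Si](C)(C)C)C(CC=C(C)C)=C(OCOC)CC2)ccc1OCOC | intermediate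
12 | (3S)-3-hydroxy-1-[2-hydroxy-4-(methoxymethoxy)-3-(3-methylbut-2-en-1-yl)cyclohexa-1,3-dien-1-yl]-3-[4-(methoxymethoxy)-3-(3-methylbut-2-en-1-yl)phenyl]propan-1-one (enol form of the beta-diketone) | CC(C)=CCc1cc([C@@H](O)CC(=O)C2=C(O)C(CC=C(C)C)=C(OCOC)CC2)ccc1OCOC | intermediate
13 | (2S)-7-(methoxymethoxy)-2-[4-(methoxymethoxy)-3-(3-methylbut-2-en-1-yl)phenyl]-8-(3-methylbut-2-en-1-yl)-2,3,5,6-tetrahydro-4H-chromen-4-one | CC(C)=CCc1cc([C@@H]2CC(=O)C3=C(O2)C(CC=C(C)C)=C(OCOC)CC3)ccc1OCOC | intermediate
14 | (2S)-7-(methoxymethoxy)-2-[4-(methoxymethoxy)-3-(3-methylbut-2-en-1-yl)phenyl]-8-(3-methylbut-2-en-1-yl)chroman-4-one | CC(C)=CCc1cc([C@@H]2CC(=O)c3ccc(OCOC)c(CC=C(C)C)c3O2)ccc1OCOC | intermediate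
15 | glabrol, (2S)-7-hydroxy-2-[4-hydroxy-3-(3-methylbut-2-en-1-yl)phenyl]-8-(3-methylbut-2-en-1-yl)chroman-4-one | CC(C)=CCc1cc([C@@H]2CC(=O)c3ccc(O)c(CC=C(C)C)c3O2)ccc1O | target

**Step count**
Total step count: 10
Longest linear sequence: 8 steps (steps 1, 2, 3, 4, 5, 8, 9, 10)

**Steps most likely to fail**

Step 8. What may go wrong: slow addition to the electron-rich aldehyde, attack through a ring carbon of the triene, poor enantioface selection on a triene that carries a ring, or ionisation at the benzylic carbon and loss of MOM during the acid stage. Fallback: the stereocentre is set on the aldehyde alone by an auxiliary-controlled acetate aldol reaction and ring A is attached afterwards by enolate acylation, so that neither the silyl triene nor a chiral catalyst is needed. It sets out from 10, with 4 as the second component, and comes back to the route at 12. The tin enolate of (4R)-3-acetyl-4-isopropyl-1,3-thiazolidine-2-thione (Sn(OTf)2, divalent tin, N-ethylpiperidine, CH2Cl2, −78 °C) adds to 10 through a chelated chair transition state in which the aldehyde approaches opposite to the isopropyl group. This should give (4R)-3-[(3S)-3-hydroxy-3-[4-(methoxymethoxy)-3-prenylphenyl]propanoyl]-4-isopropyl-1,3-thiazolidine-2-thione F1. TESOTf and 2,6-lutidine in CH2Cl2 should give (4R)-4-isopropyl-3-[(3S)-3-[4-(methoxymethoxy)-3-prenylphenyl]-3-(triethylsilyloxy)propanoyl]-1,3-thiazolidine-2-thione F2. The lithium enolate of 4 (LiHMDS, THF, −78 °C, two equivalents) displaces the thiazolidinethione of F2 on carbon and should give (3S)-1-[2-hydroxy-4-(methoxymethoxy)-3-prenylcyclohexa-1,3-dien-1-yl]-3-[4-(methoxymethoxy)-3-prenylphenyl]-3-(triethylsilyloxy)propan-1-one F3. HF·pyridine buffered with pyridine in THF removes the silyl group to give 12, which is closed to 13 with PPTS as in step 8.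

Step 3. What may go wrong: acylation of the enolate on oxygen, double acylation, or proton transfer from the more acidic product to unreacted enolate so that the reaction stalls. Fallback: the acetyl group is built by aldol addition and oxidation instead of acylation. It sets out from 4 and comes back at 5. The lithium enolate of 4 (LDA, THF, −78 °C) adds to acetaldehyde to give 6-(1-hydroxyethyl)-3-(methoxymethoxy)-2-prenylcyclohex-2-en-1-one F4 as a mixture of diastereomers that converge, and Dess–Martin periodinane with NaHCO3 in CH2Cl2 oxidises the alcohol to 5.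

Step 10. What may go wrong: acid-promoted addition of the freed phenols to the neighbouring prenyl double bonds (chroman formation), or erosion of the C2 configuration through reversible acid-induced opening at the benzylic C2–O1 bond. Fallback: the MOM groups are exchanged for silyl groups under buffered Lewis-acid conditions and the silyl ethers are hydrolysed at neutral pH, so that no protic acid meets the free prenyl phenols. It sets out from 14 and comes back at 15. TMSOTf with 2,2'-bipyridyl in MeCN at 0 °C should convert both aryl MOM ethers into (2S)-8-prenyl-2-[3-prenyl-4-(trimethylsilyloxy)phenyl]-7-(trimethylsilyloxy)chroman-4-one F5, and addition of water cleaves the aryl silyl ethers to give 15.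

**Further compounds**
F1 | step 8 | (4R)-3-[(3S)-3-hydroxy-3-[4-(methoxymethoxy)-3-(3-methylbut-2-en-1-yl)phenyl]propanoyl]-4-isopropyl-1,3-thiazolidine-2-thione | CC(C)=CCc1cc([C@@H](O)CC(=O)N2[C@H](C(C)C)CSC2=S)ccc1OCOC
F2 | step 8 | (4R)-4-isopropyl-3-[(3S)-3-[4-(methoxymethoxy)-3-(3-methylbut-2-en-1-yl)phenyl]-3-(triethylsilyloxy)propanoyl]-1,3-thiazolidine-2-thione | CC(C)=CCc1cc([C@@H](O[Si](CC)(CC)CC)CC(=O)N2[C@H](C(C)C)CSC2=S)ccc1OCOC
F3 | step 8 | (3S)-1-[2-hydroxy-4-(methoxymethoxy)-3-(3-methylbut-2-en-1-yl)cyclohexa-1,3-dien-1-yl]-3-[4-(methoxymethoxy)-3-(3-methylbut-2-en-1-yl)phenyl]-3-(triethylsilyloxy)propan-1-one | CC(C)=CCc1cc([C@@H](O[Si](CC)(CC)CC)CC(=O)C2=C(O)C(CC=C(C)C)=C(OCOC)CC2)ccc1OCOC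
F4 | step 3 | 6-(1-hydroxyethyl)-3-(methoxymethoxy)-2-(3-methylbut-2-en-1-yl)cyclohex-2-en-1-one | COCOC1=C(CC=C(C)C)C(=O)C(C(C)O)CC1
F5 | step 10 | (2S)-8-(3-methylbut-2-en-1-yl)-2-[3-(3-methylbut-2-en-1-yl)-4-(trimethylsilyloxy)phenyl]-7-(trimethylsilyloxy)chroman-4-one | CC(C)=CCc1cc([C@@H]2CC(=O)c3ccc(O[Si](C)(C)C)c(CC=C(C)C)c3O2)ccc1O[Si](C)(C)C
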